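**Plan**

- Retrosynthetic cuts, in order: the lactone O1–C2 bond, the C6–acyl bond, the C4a–C5 bond of the carbocycle, the two C8–prenyl bonds, and the C8–C8a bond. This leads back to 3-phenylglutaric anhydride, 2,2,6-trimethyl-1,3-dioxin-4-one, prenyl bromide and (R)-2-methylbutanoic acid.
- Enabling feature: the carbocycle is a cyclohexane-1,3,5-trione. Its C5–C6–C7 segment is a β-ketoacyl unit, that is, an acylketene that can be stored as a 1,3-dioxin-4-one ring. C4a is the only enolisable α-carbon of the C8a carbonyl, because C8 is quaternary.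
- Forward order: the open chain is built by dienolate acylation (C8–C8a) and gem-diprenylation (C8). The carbocycle closes first by thermal acylketene C-acylation of a silyl enol ether (C4a–C5). The acyl group then goes onto C6, and the lactone ring closes last onto O8a.
- Stereochemistry: C4 comes from catalytic enantioselective desymmetrisation of the prochiral anhydride. The side-chain centre comes from enantiopure (R)-2-methylbutanoic acid. Neither centre is acidic or involved in any later step.

Key step: step 5

Remark: atoms are named by the chromene numbering of the target (O1, C2, C3, C4, C4a, C5, C6, C7, C8, C8a), also in open-chain intermediates. (R)-2-Methylbutanoic acid is assumed to be commercially available as the single enantiomer. The CIP descriptor of C4 changes formally along the route (S in 2–7, R in 8–10, S from 11 on) because substituent priorities change; the spatial arrangement stays the same.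

Step 1
Reactants: 1 3-phenylglutaric anhydride
Product: 2 (3S)-5-oxo-3-phenyl-5-(prop-2-en-1-yloxy)pentanoic acid
Conditions: allyl alcohol (10 equiv), cinchona-alkaloid-derived bifunctional sulfonamide organocatalyst (10 mol %, the pseudoenantiomer that gives the (S)-hemiester), MTBE, rt; acid–base extraction
Reagents that add atoms: allyl alcohol, C=CCO
Why: organocatalytic enantioselective alcoholysis (desymmetrisation) of a prochiral cyclic anhydride, in which the catalyst activates the alcohol by general-base catalysis and one of the two enantiotopic carbonyl groups by hydrogen bonding, so that the C4 stereocentre is set here by catalyst control and its enantiomeric purity can be raised by crystallisation of an amine salt.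

Step 2
Reactants: 2 (3S)-5-oxo-3-phenyl-5-(prop-2-en-1-yloxy)pentanoic acid; 3 2,2,6-trimethyl-4H-1,3-dioxin-4-one
Product: 5 allyl (3S)-6-(2,2-dimethyl-4-oxo-4H-1,3-dioxin-6-yl)-5-oxo-3-phenylhexanoate, via acyl imidazolide 4 (not isolated)
Conditions: 2, CDI (1.1 equiv), THF, rt; then added to 3 (3.3 equiv) and LiN(SiMe3)2 (3.3 equiv), THF, −78 → −40 °C; aq NH4Cl
Reagents that add atoms: none
Why: crossed Claisen-type C-acylation of the γ-carbon of the lithium dienolate of 3 by an acyl imidazole, which should be far more electrophilic than the allyl ester at −78 °C, while the mild activation avoids any symmetrical anhydride-type intermediate that could exchange the two carboxyl termini and erode the C4 configuration, and the excess dienolate covers the acidic imidazole N–H and the acidic product.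

Step 3
Reactants: 5 allyl (3S)-6-(2,2-dimethyl-4-oxo-4H-1,3-dioxin-6-yl)-5-oxo-3-phenylhexanoate; 6 prenyl bromide (1-bromo-3-methylbut-2-ene)
Product: 7 allyl (3S)-6-(2,2-dimethyl-4-oxo-4H-1,3-dioxin-6-yl)-9-methyl-6-(3-methylbut-2-en-1-yl)-5-oxo-3-phenyldec-8-enoate
Conditions: 6 (2.5 equiv), Cs2CO3 (3 equiv), DMF, 0 °C → rt
Reagents that add atoms: none
Why: double C-alkylation of a doubly activated methylene (C8, flanked by the C8a ketone and the vinylogous ester carbon C7 of the dioxinone) with a soft allylic bromide, an active-methylene alkylation that installs the quaternary gem-diprenyl carbon, while the other ketone α-position (C4a) is not acidic enough for carbonate.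

Step 4
Reactants: 7 allyl (3S)-6-(2,2-dimethyl-4-oxo-4H-1,3-dioxin-6-yl)-9-methyl-6-(3-methylbut-2-en-1-yl)-5-oxo-3-phenyldec-8-enoate
Product: 8 allyl (3R,4Z)-5-[(tert-butyldimethylsilyl)oxy]-6-(2,2-dimethyl-4-oxo-4H-1,3-dioxin-6-yl)-9-methyl-6-(3-methylbut-2-en-1-yl)-3-phenyldeca-4,8-dienoate
Conditions: TBSOTf (1.3 equiv), Et3N (2 equiv), CH2Cl2, −78 → 0 °C; aq NaHCO3
Reagents that add atoms: tert-butyldimethylsilyl triflate, CC(C)(C)[Si](C)(C)OS(=O)(=O)C(F)(F)F
Why: soft enolisation and O-silylation of a ketone with a silyl triflate and an amine base, in which the quaternary C8 allows the silyl enol ether to form only towards C4a (Z expected, geometry without consequence), the ketone should silylate faster than the ester or the non-enolisable dioxinone, and no stereocentre is touched.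

Step 5
Reactants: 8 allyl (3R,4Z)-5-[(tert-butyldimethylsilyl)oxy]-6-(2,2-dimethyl-4-oxo-4H-1,3-dioxin-6-yl)-9-methyl-6-(3-methylbut-2-en-1-yl)-3-phenyldeca-4,8-dienoate
Product: 11 allyl (3S)-3-[2-hydroxy-5,5-bis(3-methylbut-2-en-1-yl)-4,6-dioxocyclohex-1-en-1-yl]-3-phenylpropanoate, via acylketene 9 (not isolated), via O-silyl trione 10 (not isolated)
Conditions: toluene (0.005 M), 110 °C, N2 sweep to remove acetone; then AcOH–THF–H2O, rt
Reagents that add atoms: none
Why: Proposed new method: heating should trigger the usual retro-hetero-Diels–Alder loss of acetone from the dioxinone to give acylketene 9, whose ketene carbon (C5) is attacked by the nucleophilic C4a of the silyl enol ether, and the resulting silyloxocarbenium/enolate zwitterion should collapse by a 1,5-silyl shift from O8a to O5 to 10, which dilute acetic acid desilylates to 11. The closest known reaction types are the stepwise hetero-[4+2] cycloaddition of dioxinone-derived acylketenes with enol ethers, which begins with the same C–C bond, and the Mukaiyama-type C-acylation of silyl enol ethers; here the second (C–O) bond of the cycloaddition would have to close a four-membered ring (O7–C7–C8–C8a), so the sequence should stop at C-acylation. The carbocycle (C4a–C8a–C8–C7–C6–C5) closes in a 6-(enolendo)-exo-dig mode at the sp carbon, with the C5=C6 enolate bond ending cis inside the ring as in any cyclohexenone. No new stereocentre survives the step (C4a is epimeric in 10 and becomes sp2 in 11), and the C4 stereocentre is not acidic and is untouched under these neutral conditions. The step needs attack by carbon at C4a in preference to attack by oxygen, to ene-type capture of the ketene by a prenyl alkene and to ketene dimerisation: O8a is capped by silicon, the quaternary C8 leaves C4a as the only enol ether carbon, the silyl enol ether is the most nucleophilic π-bond in the molecule, and high dilution disfavours dimerisation.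

Step 6
Reactants: 11 allyl (3S)-3-[2-hydroxy-5,5-bis(3-methylbut-2-en-1-yl)-4,6-dioxocyclohex-1-en-1-yl]-3-phenylpropanoate; 12 (R)-2-methylbutanoic acid
Product: 14 allyl (3S)-3-[2,6-dihydroxy-3,3-bis(3-methylbut-2-en-1-yl)-5-[(2R)-2-methylbutanoyl]-4-oxocyclohexa-1,5-dien-1-yl]-3-phenylpropanoate, via enol ester 13 (not isolated)
Conditions: 12 (1.2 equiv), DCC (1.2 equiv), DMAP (0.3 equiv), CH2Cl2, 0 °C → rt
Reagents that add atoms: none
Why: carbodiimide-mediated O-acylation of the cyclic vinylogous acid followed by DMAP-catalysed O-to-C acyl migration (Fries-type rearrangement of enol esters, the standard entry to 2-acylcyclohexane-1,3-diones) should deliver the acyl group to the unsubstituted C6, where the product is stabilised as a chelated enol, whereas acylation at the substituted C4a would be reversible, and the acyl stereocentre comes unchanged from 12 because no ketene-forming base is present.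

Step 7
Reactants: 14 allyl (3S)-3-[2,6-dihydroxy-3,3-bis(3-methylbut-2-en-1-yl)-5-[(2R)-2-methylbutanoyl]-4-oxocyclohexa-1,5-dien-1-yl]-3-phenylpropanoate
Product: 15 (3S)-3-[2,6-dihydroxy-3,3-bis(3-methylbut-2-en-1-yl)-5-[(2R)-2-methylbutanoyl]-4-oxocyclohexa-1,5-dien-1-yl]-3-phenylpropanoic acid
Conditions: Pd(PPh3)4 (5 mol %), HCO2H (3 equiv), Et3N (3 equiv), THF, rt, argon; citric acid work-up
Reagents that add atoms: none
Why: deallylation catalysed by zerovalent palladium (Tsuji–Trost ionisation of the allyl ester followed by hydride transfer from formate, releasing propene and CO2) runs under near-neutral conditions that should leave the trisubstituted prenyl alkenes, the triketone and both stereocentres untouched, and hydride capture of the π-allyl complex should outrun C-allylation of the enolised triketone.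

Step 8
Reactants: 15 (3S)-3-[2,6-dihydroxy-3,3-bis(3-methylbut-2-en-1-yl)-5-[(2R)-2-methylbutanoyl]-4-oxocyclohexa-1,5-dien-1-yl]-3-phenylpropanoic acid
Product: 16 (4S)-5-hydroxy-8,8-bis(3-methylbut-2-en-1-yl)-6-[(2R)-2-methylbutanoyl]-4-phenyl-3,4-dihydro-2H-chromene-2,7(8H)-dione
Conditions: DCC (1.1 equiv), CH2Cl2, 0 °C → rt, argon; filtration, chromatography with alcohol-free eluent
Reagents that add atoms: none
Why: carbodiimide lactonisation (6-exo-trig O-acylation of an enol) in which the C5 hydroxyl and C7 carbonyl are locked in the hydrogen-bonded 2-acyl-1,3-dione chelate, so that the free, non-chelated enol oxygen on C8a (para to the acyl group) should attack the activated carboxyl and close the dihydropyranone ring with the required regiochemistry, and no stereocentre is formed or epimerised under these neutral conditions.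

**Compound list**

1 | 3-phenylglutaric anhydride | O=C1CC(CC(=O)O1)c1ccccc1 | starting material
2 | (3S)-5-oxo-3-phenyl-5-(prop-2-en-1-yloxy)pentanoic acid | C=CCOC(=O)C[C@H](CC(=O)O)c1ccccc1 | intermediate
3 | 2,2,6-trimethyl-4H-1,3-dioxin-4-one | CC1=CC(=O)OC(C)(C)O1 | starting material
4 | allyl (3S)-5-(1H-imidazol-1-yl)-5-oxo-3-phenylpentanoate (acyl imidazolide, not isolated) | C=CCOC(=O)C[C@H](CC(=O)n1ccnc1)c1ccccc1 | intermediate
5 | allyl (3S)-6-(2,2-dimethyl-4-oxo-4H-1,3-dioxin-6-yl)-5-oxo-3-phenylhexanoate | C=CCOC(=O)C[C@H](CC(=O)CC1=CC(=O)OC(C)(C)O1)c1ccccc1 | intermediate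
6 | prenyl bromide (1-bromo-3-methylbut-2-ene) | CC(C)=CCBr | starting material
7 | allyl (3S)-6-(2,2-dimethyl-4-oxo-4H-1,3-dioxin-6-yl)-9-methyl-6-(3-methylbut-2-en-1-yl)-5-oxo-3-phenyldec-8-enoate | C=CCOC(=O)C[C@H](CC(=O)C(CC=C(C)C)(CC=C(C)C)C1=CC(=O)OC(C)(C)O1)c1ccccc1 | intermediate
8 | allyl (3R,4Z)-5-[(tert-butyldimethylsilyl)oxy]-6-(2,2-dimethyl-4-oxo-4H-1,3-dioxin-6-yl)-9-methyl-6-(3-methylbut-2-en-1-yl)-3-phenyldeca-4,8-dienoate | C=CCOC(=O)C[C@H](/C=C(\O[Si](C)(C)C(C)(C)C)C(CC=C(C)C)(CC=C(C)C)C1=CC(=O)OC(C)(C)O1)c1ccccc1 | intermediate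
9 | allyl (3R,4Z)-5-[(tert-butyldimethylsilyl)oxy]-6,6-bis(3-methylbut-2-en-1-yl)-7,9-dioxo-3-phenylnona-4,8-dienoate (acylketene, not isolated) | C=CCOC(=O)C[C@H](/C=C(\O[Si](C)(C)C(C)(C)C)C(CC=C(C)C)(CC=C(C)C)C(=O)C=C=O)c1ccccc1 | intermediate
10 | allyl (3R)-3-[2-[(tert-butyldimethylsilyl)oxy]-5,5-bis(3-methylbut-2-en-1-yl)-4,6-dioxocyclohex-2-en-1-yl]-3-phenylpropanoate (O-silyl trione, C4a epimers, not isolated) | C=CCOC(=O)C[C@H](C1C(O[Si](C)(C)C(C)(C)C)=CC(=O)C(CC=C(C)C)(CC=C(C)C)C1=O)c1ccccc1 | intermediate
11 | allyl (3S)-3-[2-hydroxy-5,5-bis(3-methylbut-2-en-1-yl)-4,6-dioxocyclohex-1-en-1-yl]-3-phenylpropanoate (one enol tautomer drawn) | C=CCOC(=O)C[C@H](C1=C(O)CC(=O)C(CC=C(C)C)(CC=C(C)C)C1=O)c1ccccc1 | intermediate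
12 | (R)-2-methylbutanoic acid | CC[C@@H](C)C(=O)O | starting material
13 | allyl (3S)-3-[2-{[(2R)-2-methylbutanoyl]oxy}-5,5-bis(3-methylbut-2-en-1-yl)-4,6-dioxocyclohex-1-en-1-yl]-3-phenylpropanoate (enol ester, one O-acyl regioisomer drawn, not isolated) | C=CCOC(=O)C[C@H](C1=C(OC(=O)[C@H](C)CC)CC(=O)C(CC=C(C)C)(CC=C(C)C)C1=O)c1ccccc1 | intermediate
14 | allyl (3S)-3-[2,6-dihydroxy-3,3-bis(3-methylbut-2-en-1-yl)-5-[(2R)-2-methylbutanoyl]-4-oxocyclohexa-1,5-dien-1-yl]-3-phenylpropanoate | C=CCOC(=O)C[C@H](C1=C(O)C(CC=C(C)C)(CC=C(C)C)C(=O)C(C(=O)[C@H](C)CC)=C1O)c1ccccc1 | intermediate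
15 | (3S)-3-[2,6-dihydroxy-3,3-bis(3-methylbut-2-en-1-yl)-5-[(2R)-2-methylbutanoyl]-4-oxocyclohexa-1,5-dien-1-yl]-3-phenylpropanoic acid | OC(=O)C[C@H](C1=C(O)C(CC=C(C)C)(CC=C(C)C)C(=O)C(C(=O)[C@H](C)CC)=C1O)c1ccccc1 | intermediate
16 | (4S)-5-hydroxy-8,8-bis(3-methylbut-2-en-1-yl)-6-[(2R)-2-methylbutanoyl]-4-phenyl-3,4-dihydro-2H-chromene-2,7(8H)-dione | CC[C@@H](C)C(=O)C1=C(O)C2=C(OC(=O)C[C@H]2c2ccccc2)C(CC=C(C)C)(CC=C(C)C)C1=O | target

**Step count and risks**

Total step count: 8. Longest linear sequence: 8 steps (1 → 16).

Steps most likely to fail: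

Step 5 (proposed new method). The ketene carbon may be captured by one of the prenyl alkenes in an ene-type process, the acylketene may dimerise, or the enol ether may lose silicon before the C–C bond forms, which would open the way to cyclisation through oxygen. The fallback uses known chemistry and sets out from 7. Thermolysis of 7 in toluene at 110 °C in the presence of methanol should trap the acylketene as 1-methyl 9-allyl (7S)-4,4-bis(3-methylbut-2-en-1-yl)-3,5-dioxo-7-phenylnonanedioate F1. Treatment with KOt-Bu in t-BuOH–THF should then bring about the classical intramolecular Claisen (Dieckmann-type) condensation of a 3,5-diketo ester, in which the C4a enolate of the C8a ketone attacks the methyl ester. After acidification the route is rejoined at 11.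

Step 3. The second alkylation may go to oxygen instead of carbon, may stall at the mono-prenyl stage for steric reasons, or may occur at the ring carbon of the dioxinone. The fallback changes the order of bond formation and sets out from 3. γ-Prenylation of the lithium dienolate of 3 (LiN(i-Pr)2, THF–DMPU, −78 °C, then 6) should give 2,2-dimethyl-6-(4-methylpent-3-en-1-yl)-4H-1,3-dioxin-4-one F2. A second identical γ-prenylation should give 6-(2,8-dimethylnona-2,7-dien-5-yl)-2,2-dimethyl-4H-1,3-dioxin-4-one F3. A third γ-deprotonation and C-acylation with acyl imidazolide 4 (from 2, as in step 2) then creates the quaternary C8 by acylation instead of alkylation, and the route is rejoined at 7.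

Step 8. The activated carboxyl may be attacked by the C5 oxygen as well as the C8a oxygen, giving poor regioselectivity of ring closure. The fallback sets out from 15 and replaces kinetic by thermodynamic control. After the DCC closure, the mixture containing (4S)-7-hydroxy-6,6-bis(3-methylbut-2-en-1-yl)-8-[(2R)-2-methylbutanoyl]-4-phenyl-3,4-dihydro-2H-chromene-2,5(6H)-dione F4 is treated with a catalytic acyl-transfer catalyst (DMAP, toluene, 40 °C). Reversible opening of the enol lactones to an acylpyridinium/enolate pair should let the regioisomers interconvert. The isomer that keeps the acyl group between a free hydroxyl and a ketone is expected to be the sink, so the route is rejoined at 16.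

**Further compounds**

F1 | step 5 | 1-methyl 9-allyl (7S)-4,4-bis(3-methylbut-2-en-1-yl)-3,5-dioxo-7-phenylnonanedioate | C=CCOC(=O)C[C@H](CC(=O)C(CC=C(C)C)(CC=C(C)C)C(=O)CC(=O)OC)c1ccccc1
F2 | step 3 | 2,2-dimethyl-6-(4-methylpent-3-en-1-yl)-4H-1,3-dioxin-4-one | CC(C)=CCCC1=CC(=O)OC(C)(C)O1
F3 | step 3 | 6-(2,8-dimethylnona-2,7-dien-5-yl)-2,2-dimethyl-4H-1,3-dioxin-4-one | CC(C)=CCC(CC=C(C)C)C1=CC(=O)OC(C)(C)O1
F4 | step 8 | (4S)-7-hydroxy-6,6-bis(3-methylbut-2-en-1-yl)-8-[(2R)-2-methylbutanoyl]-4-phenyl-3,4-dihydro-2H-chromene-2,5(6H)-dione | CC[C@@H](C)C(=O)C1=C(O)C(CC=C(C)C)(CC=C(C)C)C(=O)C2=C1OC(=O)C[C@H]2c1ccccc1
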